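**Plan**

- Feature: benzene ring B of the 5,7-dihydroxycoumarin half is a phloroglucinol in which C8, the carbon carrying the diaryl ether oxygen, lies between the oxygenated carbons C7 and C8a. Its six carbons and their oxygens map onto C2–C6 and the exocyclic CH2 of a 4-alkoxy-6-(aryloxymethyl)-2-pyranone, where that ether is still an alkyl aryl ether on an sp3 carbon.
- Retrosynthetic cuts, in order: the O-benzyl bond at C5–O; O1–C2 and C4–C4a of pyranone ring B (back to a symmetric resorcinol and ethyl propiolate); C8–C8a of benzene ring B (Claisen bond, back to the 2-pyranone); the pyranone O–C(=O) bond and the CH2–CO bond to a dioxinone dienolate; the ArO–CH2 bond and the 7-O–CH3 bond of ring A.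
- Forward: coumarin A comes intact from daphnetin. Its aryloxyacetyl chain is extended to a triketide and closed to a sacrificial 2-pyranone. That ring is opened and reclosed to benzene ring B, pyranone ring B is annulated last, and the benzyl ether is removed.
- Stereochemistry: the target has no stereocentre. The only geometric demands are the enoate geometry inherited from the pyranone in the key step and the Z cinnamate needed for lactonisation. The 8-aryloxy regiochemistry follows from the mirror symmetry of the resorcinol and the benzyl label on its para oxygen.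

Key step: step 8

Remark on the chemistry: benzyloxide in benzyl alcohol is taken as the ring-opening alkoxide so that ester exchange and addition–elimination at the benzyloxy-bearing pyranone carbon are degenerate, and the ring-opened enoate is named 2E (ester carbon and C4 cis, as in the ring).

**Route**

Step 1
Reactants: 1 daphnetin (7,8-dihydroxy-2H-chromen-2-one)
Product: 2 8-hydroxy-7-methoxy-2H-chromen-2-one
Conditions: MeI (1.05 equiv), KHCO3 (1.1 equiv), DMF, rt
Reagents that add atoms: iodomethane, CI
Why: Williamson methylation of the monoanion; the 7-OH is conjugated with the lactone carbonyl through C4a–C4=C3 and is the more acidic hydroxyl, so a hydrogen carbonate base should ionise and alkylate it selectively while the 8-OH stays protonated.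

Step 2
Reactants: 2 8-hydroxy-7-methoxy-2H-chromen-2-one; 3 tert-butyl bromoacetate
Product: 4 tert-butyl 2-[(7-methoxy-2-oxo-2H-chromen-8-yl)oxy]acetate
Conditions: K2CO3, DMF, 50 °C
Reagents that add atoms: none
Why: Williamson etherification (SN2) of the remaining phenol by an unhindered α-bromo ester; the tert-butyl ester avoids a later saponification that would open the lactone.

Step 3
Reactants: 4 tert-butyl 2-[(7-methoxy-2-oxo-2H-chromen-8-yl)oxy]acetate
Product: 5 2-[(7-methoxy-2-oxo-2H-chromen-8-yl)oxy]acetic acid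
Conditions: TFA/CH2Cl2 (1:2), rt
Reagents that add atoms: none
Why: acidolysis of a tert-butyl ester (E1 loss of the tert-butyl cation), to which the coumarin lactone and both aryl ethers are inert.

Step 4
Reactants: 5 2-[(7-methoxy-2-oxo-2H-chromen-8-yl)oxy]acetic acid
Product: 6 2-[(7-methoxy-2-oxo-2H-chromen-8-yl)oxy]acetyl chloride
Conditions: (COCl)2 (1.5 equiv), DMF (cat.), CH2Cl2, 0 °C to rt; evaporation, used crude
Reagents that add atoms: oxalyl chloride, O=C(Cl)C(=O)Cl
Why: acid chloride formation through the Vilsmeier-type chloroiminium catalyst gives the most electrophilic acyl donor, which is needed for chemoselectivity in the next step.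

Step 5
Reactants: 6 2-[(7-methoxy-2-oxo-2H-chromen-8-yl)oxy]acetyl chloride; 7 2,2,6-trimethyl-4H-1,3-dioxin-4-one
Product: 9 6-{3-[(7-methoxy-2-oxo-2H-chromen-8-yl)oxy]-2-oxopropyl}-2,2-dimethyl-4H-1,3-dioxin-4-one, via lithium dienolate 8 (not isolated)
Conditions: 7 (2.1 equiv), LiN(SiMe3)2 (2.1 equiv), THF, −78 °C; then 6 in THF, −78 °C; 1 M HCl quench
Reagents that add atoms: none
Why: γ-C-acylation of the dioxinone lithium dienolate by an acid chloride (vinylogous Claisen acylation, the standard entry to keto-dioxinones); the acid chloride should outrun the coumarin lactone at −78 °C, and the second equivalent of dienolate is consumed in deprotonating the acidic product, so no enolate is left for conjugate addition.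

Step 6
Reactants: 9 6-{3-[(7-methoxy-2-oxo-2H-chromen-8-yl)oxy]-2-oxopropyl}-2,2-dimethyl-4H-1,3-dioxin-4-one
Product: 11 4-hydroxy-6-{[(7-methoxy-2-oxo-2H-chromen-8-yl)oxy]methyl}-2H-pyran-2-one, via acylketene 10 (not isolated)
Conditions: toluene, 110 °C
Reagents that add atoms: none
Why: thermal retro-[4+2] cleavage of the dioxinone releases acetone and acylketene 10, which is trapped by the enol oxygen of the δ-ketone to give the 4-hydroxy-2-pyranone, the established dioxinone-to-pyranone route.

Step 7
Reactants: 11 4-hydroxy-6-{[(7-methoxy-2-oxo-2H-chromen-8-yl)oxy]methyl}-2H-pyran-2-one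
Product: 12 4-(benzyloxy)-6-{[(7-methoxy-2-oxo-2H-chromen-8-yl)oxy]methyl}-2H-pyran-2-one
Conditions: PhCH2OH, PPh3, DIAD, THF, 0 °C to rt
Reagents that add atoms: benzyl alcohol, OCc1ccccc1
Why: Mitsunobu O-alkylation of the vinylogous acid (pKa about 5), which for 4-hydroxy-2-pyranones is known to favour the 4-oxygen over C3.

Step 8
Reactants: 12 4-(benzyloxy)-6-{[(7-methoxy-2-oxo-2H-chromen-8-yl)oxy]methyl}-2H-pyran-2-one
Product: 15 8-[4-(benzyloxy)-2,6-dihydroxyphenoxy]-7-methoxy-2H-chromen-2-one, via benzyl keto enoate 13 (not isolated), via cyclohexenedione 14 (not isolated)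
Conditions: NaOCH2Ph (1 M in PhCH2OH, 4 equiv), degassed, Ar, 90 °C; then 2 M HCl, rt
Reagents that add atoms: none
Why: Benzyloxide adds to the lactone carbonyl C2 of 12 and the ring opens to the benzyl 2E keto enoate 13, whose ester carbon and C4 methylene stay cis as in the ring; proton exchange with benzyl alcohol then gives, besides the unproductive C4 enolate, the enolate at C6, the carbon between the ketone and the aryloxy group. That carbanion attacks the benzyl ester in a Claisen (Dieckmann-type) condensation, a 6-(enolexo)-exo-trig closure that forms the bond between the aryloxy carbon and the former lactone carbonyl (C8–C8a of the target) and gives enedione 14, which tautomerises irreversibly to resorcinol 15. The closest known reaction is the alkoxide-induced conversion of 4-methoxy-6-methyl-2-pyranone into 5-methoxyresorcinol; here the aryloxy group additionally acidifies the nucleophilic carbon. The selectivity needed is C-acylation from C6: the C4 enolate could only close a four-membered ring, O-acylation merely returns 12 and is reversible, and aromatisation drains the equilibrium. Because the alkoxide matches the 4-benzyloxy group, ester exchange and addition–elimination at C4 are degenerate and the benzyl ether stays on the oxygen para to the new ether carbon; no stereocentre is formed, and the lactone of ring A, if opened to its Z cinnamate, should reclose on acidification.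

Step 9
Reactants: 15 8-[4-(benzyloxy)-2,6-dihydroxyphenoxy]-7-methoxy-2H-chromen-2-one; 16 ethyl propiolate
Product: 18 5-(benzyloxy)-7-hydroxy-8-[(7-methoxy-2-oxo-2H-chromen-8-yl)oxy]-2H-chromen-2-one, via Z-cinnamate ester 17 (not isolated)
Conditions: 16 (1.2 equiv), Pd(OAc)2 (5 mol %), TFA/CH2Cl2 (1:3), 0 °C to rt
Reagents that add atoms: none
Why: Pd(OAc)2-catalysed alkyne hydroarylation in TFA (Fujiwara hydroarylation) adds either of the two equivalent, electron-rich CH positions of ring B anti across the propiolate, and Z cinnamate 17 lactonises onto its only free neighbouring hydroxyl because the other neighbour is the benzyl ether, which fixes the 8-aryloxy pattern.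

Step 10
Reactants: 18 5-(benzyloxy)-7-hydroxy-8-[(7-methoxy-2-oxo-2H-chromen-8-yl)oxy]-2H-chromen-2-one
Product: 19 5,7-dihydroxy-8-[(7-methoxy-2-oxo-2H-chromen-8-yl)oxy]-2H-chromen-2-one (CNP0305396.0)
Conditions: BCl3 (1 M in CH2Cl2, 4 equiv), C6HMe5 (5 equiv), CH2Cl2, −78 °C; then H2O
Reagents that add atoms: none
Why: Lewis acid debenzylation with pentamethylbenzene as benzyl cation scavenger cleaves aryl benzyl ethers at −78 °C without touching the aryl methyl ether, the diaryl ether or the two coumarin alkenes, which hydrogenolysis could reduce.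

**Compound list**

1 | daphnetin (7,8-dihydroxy-2H-chromen-2-one) | O=c1ccc2ccc(O)c(O)c2o1 | starting material
2 | 8-hydroxy-7-methoxy-2H-chromen-2-one | COc1ccc2ccc(=O)oc2c1O | intermediate
3 | tert-butyl bromoacetate | CC(C)(C)OC(=O)CBr | starting material
4 | tert-butyl 2-[(7-methoxy-2-oxo-2H-chromen-8-yl)oxy]acetate | COc1ccc2ccc(=O)oc2c1OCC(=O)OC(C)(C)C | intermediate
5 | 2-[(7-methoxy-2-oxo-2H-chromen-8-yl)oxy]acetic acid | COc1ccc2ccc(=O)oc2c1OCC(=O)O | intermediate
6 | 2-[(7-methoxy-2-oxo-2H-chromen-8-yl)oxy]acetyl chloride | COc1ccc2ccc(=O)oc2c1OCC(=O)Cl | intermediate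
7 | 2,2,6-trimethyl-4H-1,3-dioxin-4-one | CC1=CC(=O)OC(C)(C)O1 | starting material
8 | lithium 2,2-dimethyl-6-methylidene-6H-1,3-dioxin-4-olate (lithium dienolate of 7) | [Li+].C=C1C=C([O-])OC(C)(C)O1 | intermediate
9 | 6-{3-[(7-methoxy-2-oxo-2H-chromen-8-yl)oxy]-2-oxopropyl}-2,2-dimethyl-4H-1,3-dioxin-4-one | COc1ccc2ccc(=O)oc2c1OCC(=O)CC1=CC(=O)OC(C)(C)O1 | intermediate
10 | 6-[(7-methoxy-2-oxo-2H-chromen-8-yl)oxy]-3,5-dioxohex-1-en-1-one (acylketene) | COc1ccc2ccc(=O)oc2c1OCC(=O)CC(=O)C=C=O | intermediate
11 | 4-hydroxy-6-{[(7-methoxy-2-oxo-2H-chromen-8-yl)oxy]methyl}-2H-pyran-2-one | COc1ccc2ccc(=O)oc2c1OCc1cc(O)cc(=O)o1 | intermediate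
12 | 4-(benzyloxy)-6-{[(7-methoxy-2-oxo-2H-chromen-8-yl)oxy]methyl}-2H-pyran-2-one | O=c1cc(OCc2ccccc2)cc(COc2c(OC)ccc3ccc(=O)oc23)o1 | intermediate
13 | benzyl (2E)-3-(benzyloxy)-6-[(7-methoxy-2-oxo-2H-chromen-8-yl)oxy]-5-oxohex-2-enoate | O=C(OCc1ccccc1)/C=C(/OCc1ccccc1)CC(=O)COc1c(OC)ccc2ccc(=O)oc12 | intermediate
14 | 5-(benzyloxy)-2-[(7-methoxy-2-oxo-2H-chromen-8-yl)oxy]cyclohex-4-ene-1,3-dione | O=C1C=C(OCc2ccccc2)CC(=O)C1Oc1c(OC)ccc2ccc(=O)oc12 | intermediate
15 | 8-[4-(benzyloxy)-2,6-dihydroxyphenoxy]-7-methoxy-2H-chromen-2-one | Oc1cc(OCc2ccccc2)cc(O)c1Oc1c(OC)ccc2ccc(=O)oc12 | intermediate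
16 | ethyl propiolate | CCOC(=O)C#C | starting material
17 | ethyl (2Z)-3-{6-(benzyloxy)-2,4-dihydroxy-3-[(7-methoxy-2-oxo-2H-chromen-8-yl)oxy]phenyl}prop-2-enoate | CCOC(=O)/C=C\c1c(OCc2ccccc2)cc(O)c(Oc2c(OC)ccc3ccc(=O)oc23)c1O | intermediate
18 | 5-(benzyloxy)-7-hydroxy-8-[(7-methoxy-2-oxo-2H-chromen-8-yl)oxy]-2H-chromen-2-one | O=c1ccc2c(OCc3ccccc3)cc(O)c(Oc3c(OC)ccc4ccc(=O)oc34)c2o1 | intermediate
19 | 5,7-dihydroxy-8-[(7-methoxy-2-oxo-2H-chromen-8-yl)oxy]-2H-chromen-2-one (CNP0305396.0) | COc1ccc2ccc(=O)oc2c1Oc1c(O)cc(O)c2ccc(=O)oc12 | target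

Total step count: 10. Longest linear sequence: 10 steps (1 to 19).

**Steps most likely to fail**

1. Step 8. The Claisen closure may be slow, because the enolate equilibrium favours the unproductive C4 enolate and the nucleophilic carbon is secondary. On prolonged heating in alkoxide the opened lactone of ring A may then isomerise from the Z to the E cinnamate, which does not relactonise, or aryloxide may be lost from the keto ether. The fallback gives up the ring transformation for a copper-catalysed diaryl ether synthesis; it sets out from phenol 2 and comes back at 15. Phloroglucinol would be monobenzylated (PhCH2Br, K2CO3, DMF) to 5-(benzyloxy)benzene-1,3-diol F1 and protected (MeOCH2Cl, iPr2NEt) as 1-(benzyloxy)-3,5-bis(methoxymethoxy)benzene F2. F2 would be lithiated between the two acetal oxygens (n-BuLi, THF, 0 °C) and iodinated (I2) to 5-(benzyloxy)-2-iodo-1,3-bis(methoxymethoxy)benzene F3. Ullmann coupling of F3 with 2 (CuI, picolinic acid, K3PO4, DMSO, 90 °C) should give 8-[4-(benzyloxy)-2,6-bis(methoxymethoxy)phenoxy]-7-methoxy-2H-chromen-2-one F4, and HCl in MeOH would remove both methoxymethyl groups to return 15. This coupling joins two doubly ortho-substituted partners and is itself demanding.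

2. Step 5. The dienolate may attack the coumarin of ring A (1,2- or 1,4-addition) instead of the acid chloride, or the aryloxyacetyl chloride may be deprotonated to a ketene that oligomerises, so that C-acylation is lost. The fallback joins the phenol to a preformed pyranone; it sets out from phenol 2 and comes back at 12, bypassing steps 2 to 7. Triacetic acid lactone (4-hydroxy-6-methyl-2H-pyran-2-one) would be benzylated under Mitsunobu conditions (PhCH2OH, PPh3, DIAD) to 4-(benzyloxy)-6-methyl-2H-pyran-2-one F5. The 6-methyl group would be oxidised with SeO2 (dioxane, 150 °C, sealed tube) to 4-(benzyloxy)-6-oxo-6H-pyran-2-carbaldehyde F6, and NaBH4 (MeOH, 0 °C) would reduce the aldehyde to 4-(benzyloxy)-6-(hydroxymethyl)-2H-pyran-2-one F7. Mitsunobu etherification of F7 with 2 (PPh3, DIAD, THF) should then give 12.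

3. Step 9. The benzyl group may be lost or may migrate to carbon in TFA, which would open the way to the 6-aryloxy regioisomer. A second annulation may also occur at the remaining CH of ring B, or arylation may stall next to the bulky aryloxy group. The fallback replaces the one-step annulation by formylation and olefination; it sets out from 15 and comes back at 18. ortho-Formylation of 15 (MgCl2, Et3N, paraformaldehyde, MeCN, reflux) at either equivalent position should give 6-(benzyloxy)-2,4-dihydroxy-3-[(7-methoxy-2-oxo-2H-chromen-8-yl)oxy]benzaldehyde F8. Wittig reaction with Ph3P=CHCO2Et in N,N-diethylaniline at reflux would give ethyl (2E)-3-{6-(benzyloxy)-2,4-dihydroxy-3-[(7-methoxy-2-oxo-2H-chromen-8-yl)oxy]phenyl}prop-2-enoate F9, which at that temperature should isomerise and lactonise onto the adjacent hydroxyl to give 18.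

**Further compounds**

F1 | step 8 | 5-(benzyloxy)benzene-1,3-diol | Oc1cc(O)cc(OCc2ccccc2)c1
F2 | step 8 | 1-(benzyloxy)-3,5-bis(methoxymethoxy)benzene | COCOc1cc(OCOC)cc(OCc2ccccc2)c1
F3 | step 8 | 5-(benzyloxy)-2-iodo-1,3-bis(methoxymethoxy)benzene | COCOc1cc(OCc2ccccc2)cc(OCOC)c1I
F4 | step 8 | 8-[4-(benzyloxy)-2,6-bis(methoxymethoxy)phenoxy]-7-methoxy-2H-chromen-2-one | COCOc1cc(OCc2ccccc2)cc(OCOC)c1Oc1c(OC)ccc2ccc(=O)oc12
F5 | step 5 | 4-(benzyloxy)-6-methyl-2H-pyran-2-one | Cc1cc(OCc2ccccc2)cc(=O)o1
F6 | step 5 | 4-(benzyloxy)-6-oxo-6H-pyran-2-carbaldehyde | O=Cc1cc(OCc2ccccc2)cc(=O)o1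
F7 | step 5 | 4-(benzyloxy)-6-(hydroxymethyl)-2H-pyran-2-one | OCc1cc(OCc2ccccc2)cc(=O)o1
F8 | step 9 | 6-(benzyloxy)-2,4-dihydroxy-3-[(7-methoxy-2-oxo-2H-chromen-8-yl)oxy]benzaldehyde | O=Cc1c(OCc2ccccc2)cc(O)c(Oc2c(OC)ccc3ccc(=O)oc23)c1O
F9 | step 9 | ethyl (2E)-3-{6-(benzyloxy)-2,4-dihydroxy-3-[(7-methoxy-2-oxo-2H-chromen-8-yl)oxy]phenyl}prop-2-enoate | CCOC(=O)/C=C/c1c(OCc2ccccc2)cc(O)c(Oc2c(OC)ccc3ccc(=O)oc23)c1O
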